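The ten-membered carbocycle is cut back to a cyclohexane: ring C5–C10 plus the four carbons C1–C4. The key step exploits the placement of the C5 ketone and the C10 carbinol carbon, linked on one side by C6–C9 and on the other by C4–C1: an anionic oxy-Cope rearrangement forms C2–C3 and cleaves C5–C10, giving at once the ten-membered ring, the C5 ketone, the C4 methine and the (E)-C1=C10 alkene that later becomes the C10 alcohol. Its precursor is a chair cyclohexanol from (R)-carvone with equatorial 2-propenyl at C5, equatorial vinyl (and methyl) at C10, silyl ethers at C8 and C9 and isopropenyl at C7.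

Key step: step 10

Remark (assumption): germacrane locants (C1–C10 ring carbons, C11–C13 lactone carbons) are used for every intermediate, and the C4 configuration of the target is taken to be the thermodynamically preferred one next to the C5 ketone.

Step 1
Reactants: 1 (R)-carvone
Product: 2 trans-6-hydroxycarvone
Conditions: NaN(SiMe3)2, THF, −78 °C; then 2-(phenylsulfonyl)-3-phenyloxaziridine
Reagents that add atoms: 2-(phenylsulfonyl)-3-phenyloxaziridine, O=S(=O)(c1ccccc1)N1OC1c1ccccc1
Why: Kinetic deprotonation at the α′ carbon (the future C8) gives the cross-conjugated sodium dienolate, and its Davis oxidation should occur on the face opposite the neighbouring C7 isopropenyl group, setting the trans C7/C8 relationship, which is also the more stable one at this epimerisable centre.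

Step 2
Reactants: 2 trans-6-hydroxycarvone
Product: 3 silyl ether of 2
Conditions: TBSCl, imidazole, DMF, rt
Reagents that add atoms: tert-butyldimethylsilyl chloride, CC(C)(C)[Si](C)(C)Cl
Why: Standard silylation of a secondary alcohol; the tert-butyldimethylsilyl ether should survive every basic, organometallic and oxidative step up to step 16, and no stereocentre is touched.

Step 3
Reactants: 3 silyl ether of 2
Product: 4 epoxy ketone
Conditions: H2O2 (30% aq.), NaOH (cat.), MeOH, 0 °C
Reagents that add atoms: hydrogen peroxide, OO
Why: Weitz–Scheffer nucleophilic epoxidation touches only the electron-poor enone alkene and not the isopropenyl group; the two new centres are erased again in steps 4 and 5, so their configuration (expected anti to the isopropenyl group) is immaterial.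

Step 4
Reactants: 4 epoxy ketone
Product: 5 transposed allylic alcohol
Conditions: N2H4·H2O, AcOH (cat.), MeOH, 0 °C to rt
Reagents that add atoms: none
Why: Wharton transposition: the epoxy hydrazone fragments with loss of nitrogen to the allylic alcohol, moving the oxygen from C9 to C5 and the alkene to C9=C10 while C7 and C8 stay untouched.

Step 5
Reactants: 5 transposed allylic alcohol
Product: 6 transposed enone
Conditions: MnO2, CH2Cl2, rt
Reagents that add atoms: none
Why: Chemoselective MnO2 oxidation of the secondary allylic alcohol gives the 1,3-transposed carvone skeleton with the C5 ketone, the C9=C10 enone alkene and the C8 oxygen in the γ-position.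

Step 6
Reactants: 6 transposed enone; 7 vinylmagnesium bromide (CH2=CHMgBr)
Product: 8 tertiary vinyl carbinol
Conditions: CeCl3, THF, −78 °C
Reagents that add atoms: none
Why: 1,2-Addition of the weakly basic organocerium reagent to the enone carbonyl avoids conjugate addition and enolisation; as in 1,2-additions to carvone the nucleophile should attack axially on the face opposite the C7 isopropenyl group, placing the new C5 hydroxyl cis to it.

Step 7
Reactants: 8 tertiary vinyl carbinol
Product: 9 epoxy alcohol
Conditions: VO(acac)2 (cat.), tBuOOH, CH2Cl2, 0 °C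
Reagents that add atoms: tert-butyl hydroperoxide, CC(C)(C)OO
Why: Hydroxyl-directed vanadium-catalysed epoxidation: the tertiary allylic hydroxyl delivers oxygen to its own face of the trisubstituted C9=C10 alkene, which is also the face opposite the C8 silyl ether, and this sets C9 while the vinyl and isopropenyl groups are left alone.

Step 8
Reactants: 9 epoxy alcohol
Product: 10 2-methyl-2-vinylcyclohexanone
Conditions: Et3SiOTf, 2,6-lutidine, CH2Cl2, −78 °C
Reagents that add atoms: triethylsilyl trifluoromethanesulfonate, CC[Si](CC)(CC)OS(=O)(=O)C(F)(F)F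
Why: Semipinacol rearrangement of a 2,3-epoxy alcohol: silylation of the epoxide oxygen triggers ionisation at the tertiary C10, the C5 vinyl group standing antiperiplanar to the breaking C10–O bond migrates with inversion at C10, the C5 ketone is regenerated and the silyl group stays on the C9 oxygen, so C9 is retained and the quaternary C10 is set with vinyl trans to the C9 oxygen.

Step 9
Reactants: 10 2-methyl-2-vinylcyclohexanone; 11 isopropenylmagnesium bromide (CH2=C(CH3)MgBr)
Product: 12 rearrangement precursor
Conditions: CeCl3, THF, −78 to 0 °C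
Reagents that add atoms: none
Why: Organocerium 1,2-addition to a hindered, enolisable ketone; the chair is locked by the three equatorial groups at C7–C9 and the bulky reagent is expected to enter along the equatorial trajectory, away from the axial hydrogens at C7 and C9, giving the axial alcohol with the 2-propenyl group equatorial and trans to the vinyl group (a C5 epimer, if formed, is separated here).

Step 10
Reactants: 12 rearrangement precursor
Product: 15 (E)-cyclodec-5-enone, via potassium alkoxide 13 (not isolated), via potassium enolate 14 (not isolated)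
Conditions: KH, 18-crown-6, THF, 0 °C to rt; then MeOH, −78 °C
Reagents that add atoms: none
Why: KH with 18-crown-6 gives the dissociated potassium alkoxide 13, in which the weakened C5–C10 bond breaks as C2–C3 forms in a concerted [3,3] shift (anionic oxy-Cope rearrangement; closest known type: ring expansion of trans-1,2-dialkenylcyclohexanols to (E)-cyclodec-5-enones). The ten-membered ring arises by a four-atom enlargement of the cyclohexane, not by end-to-end cyclisation, so no dilution is needed, and the shift passes through a chair-like six-centre array fused to the chair cyclohexane. Because both alkenyl groups are equatorial and trans (secured in steps 8 and 9), the ring bond C9–C10 sits pseudo-equatorial in that array and the new C1=C10 alkene should be E, as the directed epoxidation of step 12 requires. The C4 stereocentre is created when the ring enolate 14 is protonated at low temperature from its outer face; it lies next to the C5 ketone and can be equilibrated with DBU if the kinetic outcome is unfavourable. The selectivity needed is the alkene geometry and a clean [3,3] path: the silyl ethers at C8 and C9 are too remote from the C5 alkoxide to migrate and the molecule holds no second 1,5-diene.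

Step 11
Reactants: 15 (E)-cyclodec-5-enone
Product: 16 C9 allylic alcohol
Conditions: HF·pyridine, pyridine, THF, 0 °C
Reagents that add atoms: none
Why: Selective cleavage of the secondary triethylsilyl ether beside the more robust tert-butyldimethylsilyl ether with buffered fluoride frees the allylic C9 hydroxyl without acid strong enough to provoke transannular reactions between the ketone and the alkene.

Step 12
Reactants: 16 C9 allylic alcohol
Product: 17 epoxy alcohol
Conditions: VO(acac)2 (cat.), tBuOOH, CH2Cl2, 0 °C
Reagents that add atoms: tert-butyl hydroperoxide, CC(C)(C)OO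
Why: Hydroxyl-directed vanadium-catalysed epoxidation: with H9 eclipsing the C10 methyl group (least A(1,2) strain) the C9 hydroxyl lies over the outer face of the (E)-C1=C10 alkene and delivers oxygen there (erythro epoxy alcohol), which sets the C10 configuration of the target and leaves the isopropenyl group untouched.

Step 13
Reactants: 17 epoxy alcohol
Product: 18 hydroxy selenide
Conditions: PhSeH, Ti(OiPr)4, CH2Cl2, rt
Reagents that add atoms: benzeneselenol, [SeH]c1ccccc1
Why: Ti(OiPr)4-mediated opening of a 2,3-epoxy alcohol by a soft nucleophile: titanium bound to the C9 oxygen activates the oxirane and the selenol attacks the distal secondary C1 in SN2 fashion, so the C10–O bond and the C10 configuration are kept and the C5 ketone, which a hydride reagent would reduce, is not touched.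

Step 14
Reactants: 18 hydroxy selenide
Product: 19 9,10-diol
Conditions: Bu3SnH, AIBN (cat.), PhMe, 80 °C
Reagents that add atoms: none
Why: Radical chain reduction of the alkyl phenyl selenide replaces selenium by hydrogen at C1 under neutral conditions that leave ketone, isopropenyl group, diol and silyl ether alone.

Step 15
Reactants: 19 9,10-diol; 20 (R)-2-methylbutanoic acid
Product: 21 C9 ester
Conditions: DCC, DMAP (cat.), CH2Cl2, 0 °C to rt
Reagents that add atoms: none
Why: Steglich esterification of the only acylable hydroxyl (C9–OH is secondary, C10–OH tertiary, C8 silylated); the mild carbodiimide activation should keep the α-stereocentre of the acid intact.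

Step 16
Reactants: 21 C9 ester
Product: 22 C8 alcohol
Conditions: HF·pyridine, THF, 0 °C to rt
Reagents that add atoms: none
Why: Fluoride-mediated desilylation under slightly acidic conditions, chosen over basic fluoride sources so that the C9 acyl group does not migrate to the freed C8 hydroxyl.

Step 17
Reactants: 22 C8 alcohol
Product: 23 C12 allylic alcohol
Conditions: SeO2 (cat.), tBuOOH, CH2Cl2, rt
Reagents that add atoms: tert-butyl hydroperoxide, CC(C)(C)OO
Why: SeO2-catalysed allylic oxidation (ene reaction followed by [2,3]-sigmatropic shift) converts the methyl group of the isopropenyl unit into the primary allylic alcohol; the methyl group is normally preferred over the allylic methine C7–H and no other alkene is left in the molecule.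

Step 18
Reactants: 23 C12 allylic alcohol
Product: 26 ineupatorolide A, via hydroxy enal 24 (not isolated), via lactol 25 (not isolated)
Conditions: MnO2, CH2Cl2, rt
Reagents that add atoms: none
Why: Oxidative lactonisation of a 2-methylene-1,4-diol: MnO2 oxidises the primary allylic alcohol to the enal, the C8 hydroxyl closes onto it to the five-membered lactol (5-exo-trig), and this allylic hemiacetal is oxidised on to the α-methylene γ-lactone, whose trans ring fusion follows from the C7/C8 configuration already present.

Compound list
1 | (R)-carvone, (5R)-2-methyl-5-(prop-1-en-2-yl)cyclohex-2-en-1-one | O=C1C[C@H](C(C)=C)CC=C1C | starting material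
2 | trans-6-hydroxycarvone, (5S,6S)-6-hydroxy-2-methyl-5-(prop-1-en-2-yl)cyclohex-2-en-1-one; hydroxyl trans to isopropenyl, carbinol carbon is the future C8 | O=C1[C@@H](O)[C@H](C(C)=C)CC=C1C | intermediate
3 | tert-butyldimethylsilyl ether of 2 | O=C1[C@@H](O[Si](C)(C)C(C)(C)C)[C@H](C(C)=C)CC=C1C | intermediate
4 | 2,3-epoxide of 3, oxirane oxygen trans to the isopropenyl group | O=C1[C@@H](O[Si](C)(C)C(C)(C)C)[C@H](C(C)=C)C[C@H]2O[C@@]12C | intermediate
5 | (4R,5S)-4-(tert-butyldimethylsilyloxy)-2-methyl-5-(prop-1-en-2-yl)cyclohex-2-en-1-ol, hydroxyl trans to isopropenyl (C5 carbinol, C9=C10 alkene) | O[C@@H]1C[C@@H](C(C)=C)[C@H](O[Si](C)(C)C(C)(C)C)C=C1C | intermediate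
6 | (4R,5S)-4-(tert-butyldimethylsilyloxy)-2-methyl-5-(prop-1-en-2-yl)cyclohex-2-en-1-one (C5 ketone, C9=C10, C8 OTBS trans to C7 isopropenyl) | O=C1C[C@@H](C(C)=C)[C@H](O[Si](C)(C)C(C)(C)C)C=C1C | intermediate
7 | vinylmagnesium bromide, CH2=CHMgBr | C=C[Mg]Br | starting material
8 | 1-vinyl adduct of 6: tertiary C5 alcohol, hydroxyl cis and vinyl trans to the C7 isopropenyl group | C=C[C@]1(O)C[C@@H](C(C)=C)[C@H](O[Si](C)(C)C(C)(C)C)C=C1C | intermediate
9 | C9,C10-epoxide of 8, oxirane oxygen cis to the C5 hydroxyl and trans to the C8 silyl ether | C=C[C@]1(O)C[C@@H](C(C)=C)[C@H](O[Si](C)(C)C(C)(C)C)[C@H]2O[C@@]12C | intermediate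
10 | 2-methyl-2-vinylcyclohexanone: C5 ketone; C10 methyl cis and vinyl trans to the C9 triethylsilyloxy group; C7 isopropenyl, C8 OTBS and C9 OTES mutually trans (all equatorial) | O=C1C[C@@H](C(C)=C)[C@H](O[Si](C)(C)C(C)(C)C)[C@@H](O[Si](CC)(CC)CC)[C@]1(C)C=C | intermediate
11 | isopropenylmagnesium bromide, CH2=C(CH3)MgBr | C=C(C)[Mg]Br | starting material
12 | rearrangement precursor, trans-1-(2-propenyl)-2-vinylcyclohexanol: C5 hydroxyl axial and cis to the C10 vinyl group, C5 2-propenyl equatorial and cis to the C10 methyl; C7–C9 as in 10 | C=C(C)[C@@]1(O)C[C@@H](C(C)=C)[C@H](O[Si](C)(C)C(C)(C)C)[C@@H](O[Si](CC)(CC)CC)[C@]1(C)C=C | intermediate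
13 | potassium alkoxide of 12 | C=C(C)[C@@]1([O-])C[C@@H](C(C)=C)[C@H](O[Si](C)(C)C(C)(C)C)[C@@H](O[Si](CC)(CC)CC)[C@]1(C)C=C.[K+] | intermediate (not isolated)
14 | potassium enolate of 15: ten-membered ring, C4=C5 enolate with ring carbons C3 and C6 trans, (E)-C1=C10 | C/C1=C(/[O-])C[C@@H](C(C)=C)[C@H](O[Si](C)(C)C(C)(C)C)[C@@H](O[Si](CC)(CC)CC)/C(C)=C/CC1.[K+] | intermediate (not isolated)
15 | (E)-cyclodec-5-enone: (4R)-methyl, C5 ketone, C7 isopropenyl, C8 OTBS, C9 OTES, methyl on C10 of the (E)-C1=C10 alkene | O=C1C[C@@H](C(C)=C)[C@H](O[Si](C)(C)C(C)(C)C)[C@@H](O[Si](CC)(CC)CC)/C(C)=C/CC[C@H]1C | intermediate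
16 | C9 allylic alcohol from 15 (OTES replaced by OH) | O=C1C[C@@H](C(C)=C)[C@H](O[Si](C)(C)C(C)(C)C)[C@@H](O)/C(C)=C/CC[C@H]1C | intermediate
17 | 1,10-epoxide of 16, oxirane oxygen on the face of the C9 hydroxyl (erythro), C10 configured as in the target | O=C1C[C@@H](C(C)=C)[C@H](O[Si](C)(C)C(C)(C)C)[C@@H](O)[C@@]2(C)O[C@@H]2CC[C@H]1C | intermediate
18 | hydroxy selenide: C1 phenylselanyl (inverted at C1), C9 and C10 hydroxyls | O=C1C[C@@H](C(C)=C)[C@H](O[Si](C)(C)C(C)(C)C)[C@@H](O)[C@@](C)(O)[C@@H]([Se]c2ccccc2)CC[C@H]1C | intermediate
19 | 9,10-diol with C1 methylene, C10 tertiary alcohol as in the target | O=C1C[C@@H](C(C)=C)[C@H](O[Si](C)(C)C(C)(C)C)[C@@H](O)[C@@](C)(O)CCC[C@H]1C | intermediate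
20 | (R)-2-methylbutanoic acid | CC[C@@H](C)C(=O)O | starting material
21 | C9 (R)-2-methylbutanoate of 19 | O=C1C[C@@H](C(C)=C)[C@H](O[Si](C)(C)C(C)(C)C)[C@@H](OC(=O)[C@H](C)CC)[C@@](C)(O)CCC[C@H]1C | intermediate
22 | C8 alcohol from 21 (OTBS replaced by OH) | O=C1C[C@@H](C(C)=C)[C@H](O)[C@@H](OC(=O)[C@H](C)CC)[C@@](C)(O)CCC[C@H]1C | intermediate
23 | C12 primary allylic alcohol: C7 carries a 3-hydroxyprop-1-en-2-yl group | O=C1C[C@@H](C(CO)=C)[C@H](O)[C@@H](OC(=O)[C@H](C)CC)[C@@](C)(O)CCC[C@H]1C | intermediate
24 | hydroxy enal: C7 carries a 3-oxoprop-1-en-2-yl group | O=C1C[C@@H](C(C=O)=C)[C@H](O)[C@@H](OC(=O)[C@H](C)CC)[C@@](C)(O)CCC[C@H]1C | intermediate (not isolated)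
25 | lactol between C12 and O8 (either anomer) | C=C1C(O)O[C@@H]2[C@@H](OC(=O)[C@H](C)CC)[C@@](C)(O)CCC[C@@H](C)C(=O)C[C@@H]12 | intermediate (not isolated)
26 | ineupatorolide A | C=C1C(=O)O[C@@H]2[C@@H](OC(=O)[C@H](C)CC)[C@@](C)(O)CCC[C@@H](C)C(=O)C[C@@H]12 | target

Total steps: 18. Longest linear sequence: 18 steps, from 1 to 26.

Steps most likely to fail

Step 9. What may go wrong is poor or even inverted facial selectivity in the carbonyl addition. The axial C10 methyl group flanks the equatorial trajectory, so entry anti to it may compete or dominate. The resulting cis-dialkenyl C5 epimer would pass through the chair array to the Z alkene. The fallback changes the order of bond formation at C5 so that oxygen, not carbon, arrives last and on the face opposite the axial methyl. Setting out from 10, enolisation toward C6 with KN(SiMe3)2 and trapping with PhNTf2 gives enol triflate F1. Suzuki coupling with isopropenylboronic acid pinacol ester (Pd(PPh3)4, K3PO4) gives 1,3-diene F2. Buffered mCPBA should epoxidise the trisubstituted ring alkene of the diene on the face opposite the C10 methyl, giving vinyl epoxide F3, though chemoselectivity over the isopropenyl group may be modest. LiBHEt3 then delivers hydride to the secondary C6 in a trans-diaxial SN2 opening, and the route is rejoined at 12.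

Step 13. What may go wrong is slow or misdirected epoxide opening. Backside approach to C1 points toward the interior of the ten-membered ring, so ionisation at the tertiary C10 or transannular attack by the C5 carbonyl oxygen may compete. The fallback uses a small hydride nucleophile with the ketone masked. Setting out from 16, 1,2-bis(trimethylsilyloxy)ethane with catalytic TMSOTf at −78 °C gives dioxolane F4. Directed epoxidation as in step 12 gives epoxy alcohol F5. LiBHEt3 opens it at C1 to diol F6. Esterification with 20 as in step 15 gives ester F7. Aqueous acetic acid removes the dioxolane, and the route is rejoined at 21.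

Step 17. What may go wrong is unselective or incomplete allylic oxidation: attack at the allylic methine C7–H, oxidation next to the C5 ketone, or over-oxidation. The fallback brings in the C12 oxygen by halogenation and substitution. Setting out from 22, ene-type allylic chlorination of the isopropenyl group with NaOCl and CeCl3·7H2O gives allylic chloride F8. N-Methylmorpholine N-oxide converts the chloride into the enal, and the route is rejoined at 24, which goes on to 25 and 26 with MnO2 as in step 18.

Further compounds
F1 | step 9 | enol triflate of 10 (C5 triflyloxy, C5=C6) | FC(F)(F)S(=O)(=O)OC1=C[C@@H](C(C)=C)[C@H](O[Si](C)(C)C(C)(C)C)[C@@H](O[Si](CC)(CC)CC)[C@]1(C)C=C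
F2 | step 9 | 1,3-diene (C5=C6 ring alkene bearing 2-propenyl at C5) | C=C(C)C1=C[C@@H](C(C)=C)[C@H](O[Si](C)(C)C(C)(C)C)[C@@H](O[Si](CC)(CC)CC)[C@]1(C)C=C
F3 | step 9 | vinyl epoxide (C5,C6-oxirane, oxygen trans to the C10 methyl) | C=C(C)[C@@]12O[C@@H]1[C@@H](C(C)=C)[C@H](O[Si](C)(C)C(C)(C)C)[C@@H](O[Si](CC)(CC)CC)[C@]2(C)C=C
F4 | step 13 | dioxolane (ethylene ketal of 16 at C5) | O1CCOC12C[C@@H](C(C)=C)[C@H](O[Si](C)(C)C(C)(C)C)[C@@H](O)/C(C)=C/CC[C@H]2C
F5 | step 13 | epoxy alcohol (1,10-epoxide of F4, oxygen syn to C9–OH) | O1CCOC12C[C@@H](C(C)=C)[C@H](O[Si](C)(C)C(C)(C)C)[C@@H](O)[C@@]3(C)O[C@@H]3CC[C@H]2C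
F6 | step 13 | diol (9,10-diol ketal) | O1CCOC12C[C@@H](C(C)=C)[C@H](O[Si](C)(C)C(C)(C)C)[C@@H](O)[C@@](C)(O)CCC[C@H]2C
F7 | step 13 | ester (C9 (R)-2-methylbutanoate of F6) | O1CCOC12C[C@@H](C(C)=C)[C@H](O[Si](C)(C)C(C)(C)C)[C@@H](OC(=O)[C@H](C)CC)[C@@](C)(O)CCC[C@H]2C
F8 | step 17 | allylic chloride (C12 chloride of 22) | O=C1C[C@@H](C(CCl)=C)[C@H](O)[C@@H](OC(=O)[C@H](C)CC)[C@@](C)(O)CCC[C@H]1C
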